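**Retrosynthetic overview**
- Target ⇐ desilylation and side-chain ester hydrolysis ⇐ C8 methyl by Negishi coupling of a C7=C8 enol triflate; the C3 ester by acylating the 3α-alkoxide obtained by hydride reduction of a 2α-silyloxy-3-ketone (Rubottom oxidation).
- C9 side chain (an (R)-iodide from monomethyl (S)-3-methylglutarate) by alkylating the regiodefined enolate that results from conjugate methyl addition (sets C10, then C9) to a bicyclic enone.
- Bicyclic enone ⇐ Birch reduction and hydrolysis of the anisole ring of a dihydronaphthalenol; C5 is set by equilibration under a CBS-derived carbinol at C3.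
- Key step: exhaustive C-methylation of 6-methoxy-2-naphthol (alkylative dearomatization), which creates the gem-dimethyl carbon C4.
- Ring order: both rings come from the naphthalene; ring A is dearomatized first (step 1), ring B second (step 3).

Assumption: the SMILES is read literally, so the decalin is cis-fused (H-5 and the C10 methyl on the same face, called β), the C9 chain is β (H-9 α), and the 2-OH and 3-acyloxy groups are α; labdane numbering (C1 to C15; ring A = C1–C5/C10, ring B = C5–C10) is used for the bicyclic compounds.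

**Route**

Step 1
Reactants: 1 6-methoxynaphthalen-2-ol
Product: 2 6-methoxy-1,1-dimethylnaphthalen-2(1H)-one
Conditions: KOtBu (2.5 equiv), MeI (4 equiv), t-BuOH, 23 to 50 °C
Reagents that add atoms: iodomethane, CI
Why: Alkylative dearomatization of a 2-naphthoxide: in the hydrogen-bonding solvent both methylations occur at C1 (the second on the 1-methyl-2-naphthoxide), which breaks the aromaticity of ring A and builds the future C4 gem-dimethyl carbon without a stereocentre.

Step 2
Reactants: 2 6-methoxy-1,1-dimethylnaphthalen-2(1H)-one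
Product: 3 (R)-6-methoxy-1,1-dimethyl-1,2-dihydronaphthalen-2-ol
Conditions: (S)-2-methyl-CBS-oxazaborolidine (10 mol%), catecholborane (1.5 equiv), toluene, −78 °C; aq. NaOH wash
Reagents that add atoms: none
Why: Corey–Bakshi–Shibata reduction, 1,2-selective on the enone; with the quaternary C1 as the large group the (S)-catalyst gives the (R)-carbinol (the later 3α-oxygen).

Step 3
Reactants: 3 (R)-6-methoxy-1,1-dimethyl-1,2-dihydronaphthalen-2-ol
Product: 6 (4aS,6R)-6-hydroxy-5,5-dimethyl-4,4a,5,6,7,8-hexahydronaphthalen-2(3H)-one, via dienol methyl ether 4 (not isolated), via nonconjugated enone 5 (not isolated)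
Conditions: Li (10 equiv), NH3/THF, t-BuOH, −78 to −33 °C; NH4Cl; then 2 M HCl, THF/MeOH, 23 °C, 16 h
Reagents that add atoms: water, O
Why: Birch reduction of the anisole ring (the styrenic C=C is saturated in the same flask), then enol ether hydrolysis and conjugation as in 19-nor-steroid syntheses; C4a (labdane C5) equilibrates through the dienol and prefers H-4a cis to H-6 so that the hydroxyl is equatorial (about 3–4:1 expected), and the minor 4a-epimer is separated and returned to the same acid.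

Step 4
Reactants: 6 (4aS,6R)-6-hydroxy-5,5-dimethyl-4,4a,5,6,7,8-hexahydronaphthalen-2(3H)-one
Product: 7 4,4,10β-trimethyl-3α,8-bis(trimethylsilyloxy)-5βH-decal-8-ene (labdane locants; C8=C9 silyl enol ether)
Conditions: Me2CuLi (3 equiv), TMSCl (5 equiv), Et3N, THF, −78 to −30 °C
Reagents that add atoms: lithium dimethylcuprate, [Li+].C[Cu-]C; chlorotrimethylsilane, C[Si](C)(C)Cl
Why: TMSCl-accelerated cuprate conjugate addition; methyl enters C10 on the face of H-5 (the classical outcome for these octalones, reinforced by the axial C4 methyl on the other face), giving the cis-fused decalin, and the enolate is trapped regiospecifically while the hydroxyl is silylated.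

Step 5
Reactants: 8 (S)-5-methoxy-3-methyl-5-oxopentanoic acid (monomethyl (S)-3-methylglutarate)
Product: 9 methyl (S)-5-hydroxy-3-methylpentanoate
Conditions: BH3·SMe2 (1.1 equiv), THF, −10 to 23 °C; MeOH quench; used directly
Reagents that add atoms: none
Why: Chemoselective borane reduction of the carboxylic acid in the presence of the ester; the stereocentre is not touched.

Step 6
Reactants: 9 methyl (S)-5-hydroxy-3-methylpentanoate
Product: 10 methyl (R)-5-iodo-3-methylpentanoate
Conditions: I2, PPh3, imidazole, CH2Cl2, 0 °C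
Reagents that add atoms: iodine, [I][I]
Why: Appel-type iodination (Garegg–Samuelsson) of the primary alcohol; the stereocentre is unchanged (the descriptor changes only by priority).

Step 7
Reactants: 7 4,4,10β-trimethyl-3α,8-bis(trimethylsilyloxy)-5βH-decal-8-ene; 10 methyl (R)-5-iodo-3-methylpentanoate
Product: 13 methyl (13S)-3α-hydroxy-8-oxo-17-nor-5β-labdan-15-oate, via lithium enolate 11 (not isolated), via trimethylsilyl ether 12 (not isolated)
Conditions: MeLi (1.05 equiv), THF, 0 °C; then 10 (2 equiv), HMPA, −40 to 23 °C; 1 M HCl work-up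
Reagents that add atoms: none
Why: Regiospecific enolate alkylation (lithium enolate released from the silyl enol ether); the iodide approaches C9 on the convex β face, anti to the axial C1 methylene of ring A, so the chain ends cis to the C10 methyl, and the acid wash frees the 3-hydroxyl.

Step 8
Reactants: 13 methyl (13S)-3α-hydroxy-8-oxo-17-nor-5β-labdan-15-oate
Product: 14 methyl (13S)-3α-hydroxy-8-(trifluoromethanesulfonyloxy)-17-nor-5β-labd-7-en-15-oate
Conditions: KN(SiMe3)2 (2.2 equiv), THF, −78 °C; PhNTf2 (1.2 equiv), −78 to 0 °C; NH4Cl work-up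
Reagents that add atoms: N-phenylbis(trifluoromethanesulfonimide), O=S(=O)(N(c1ccccc1)S(=O)(=O)C(F)(F)F)C(F)(F)F
Why: Kinetic enolization at the unhindered C7 methylene (C9–H is tertiary and next to the quaternary C10; the hindered alkoxide is a spectator) followed by O-triflation fixes the later C7=C8 double bond.

Step 9
Reactants: 14 methyl (13S)-3α-hydroxy-8-(trifluoromethanesulfonyloxy)-17-nor-5β-labd-7-en-15-oate
Product: 15 methyl (13S)-3-oxo-8-(trifluoromethanesulfonyloxy)-17-nor-5β-labd-7-en-15-oate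
Conditions: Dess–Martin periodinane (1.3 equiv), NaHCO3, CH2Cl2, 23 °C
Reagents that add atoms: none
Why: Dess–Martin oxidation of the hindered secondary alcohol, which has served its purpose of fixing C5; C5, C9 and C10 are not enolizable toward this ketone.

Step 10
Reactants: 15 methyl (13S)-3-oxo-8-(trifluoromethanesulfonyloxy)-17-nor-5β-labd-7-en-15-oate
Product: 17 methyl (13S)-2α-(tert-butyldimethylsilyloxy)-3-oxo-8-(trifluoromethanesulfonyloxy)-17-nor-5β-labd-7-en-15-oate, via silyl enol ether 16 (not isolated)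
Conditions: TBSOTf (1.3 equiv), Et3N, CH2Cl2, 0 °C; then mCPBA (1.1 equiv), NaHCO3, hexane/CH2Cl2, −20 to 0 °C
Reagents that add atoms: tert-butyldimethylsilyl trifluoromethanesulfonate, CC(C)(C)[Si](C)(C)OS(=O)(=O)C(F)(F)F; 3-chloroperbenzoic acid, OOC(=O)c1cccc(Cl)c1
Why: Rubottom oxidation; enolization can only go toward C2 (C4 is quaternary), the peracid attacks C2 from the α face because the β face of ring A carries the syn-axial C10 and C4β methyls (conformer with C4 equatorial on ring B and the C9 chain pseudoaxial), and silyl migration gives the 2α-silyloxy ketone while the enol triflate is inert.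

Step 11
Reactants: 18 (S)-2-hydroxy-2-methylbutanoic acid
Product: 20 (S)-2-methyl-2-(triethylsilyloxy)butanoyl chloride, via bis(triethylsilyl) derivative 19 (not isolated)
Conditions: TESCl (2.2 equiv), imidazole, DMF, 23 °C; then (COCl)2 (1.2 equiv), DMF (cat.), CH2Cl2, 0 to 23 °C
Reagents that add atoms: chlorotriethylsilane, CC[Si](Cl)(CC)CC; oxalyl chloride, ClC(=O)C(Cl)=O
Why: Silylation followed by silyl ester to acid chloride exchange under neutral conditions; the quaternary stereocentre cannot epimerize.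

Step 12
Reactants: 17 methyl (13S)-2α-(tert-butyldimethylsilyloxy)-3-oxo-8-(trifluoromethanesulfonyloxy)-17-nor-5β-labd-7-en-15-oate; 20 (S)-2-methyl-2-(triethylsilyloxy)butanoyl chloride
Product: 22 methyl (13S)-2α-(tert-butyldimethylsilyloxy)-3α-[(S)-2-methyl-2-(triethylsilyloxy)butanoyloxy]-8-(trifluoromethanesulfonyloxy)-17-nor-5β-labd-7-en-15-oate, via lithium alkoxide 21 (not isolated)
Conditions: LiBH(sec-Bu)3 (1.1 equiv), THF, −78 °C; then 20 (2 equiv), DMAP (1 equiv), −78 to 23 °C
Reagents that add atoms: none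
Why: Bulky-borohydride reduction with equatorial (β-face) hydride delivery, the axial α trajectory being blocked by the axial C6 methylene and the 2α-silyloxy group, gives the axial 3α-alkoxide cis to O-2, which is acylated in the same flask by the acid chloride (nucleophilic acyl substitution).

Step 13
Reactants: 22 the enol triflate ester from step 12
Product: 23 methyl (13S)-2α-(tert-butyldimethylsilyloxy)-3α-[(S)-2-methyl-2-(triethylsilyloxy)butanoyloxy]-5β-labd-7-en-15-oate
Conditions: MeZnCl (3 equiv), Pd(PPh3)4 (5 mol%), THF, 50 °C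
Reagents that add atoms: methylzinc chloride, C[Zn]Cl
Why: Negishi cross-coupling of the enol triflate installs the C8 methyl on the pre-positioned C7=C8 double bond and tolerates the esters and silyl ethers.

Step 14
Reactants: 23 methyl (13S)-2α-(tert-butyldimethylsilyloxy)-3α-[(S)-2-methyl-2-(triethylsilyloxy)butanoyloxy]-5β-labd-7-en-15-oate
Product: 24 (13S)-2α-(tert-butyldimethylsilyloxy)-3α-[(S)-2-methyl-2-(triethylsilyloxy)butanoyloxy]-5β-labd-7-en-15-oic acid
Conditions: LiOH (3 equiv), THF/MeOH/H2O, 23 °C; 1 M HCl to pH 3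
Reagents that add atoms: lithium hydroxide, [Li+].[OH-]
Why: Saponification of the unhindered methyl ester; the C3 ester (α-quaternary acyl on a neopentyl axial oxygen) resists, and the silyl group on O-2 excludes acyl migration under base.

Step 15
Reactants: 24 (13S)-2α-(tert-butyldimethylsilyloxy)-3α-[(S)-2-methyl-2-(triethylsilyloxy)butanoyloxy]-5β-labd-7-en-15-oic acid
Product: 25 (13S)-2α-hydroxy-3α-[(S)-2-hydroxy-2-methylbutanoyloxy]-5β-labd-7-en-15-oic acid (CNP0305549.1)
Conditions: HF·pyridine, pyridine/THF, 0 to 23 °C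
Reagents that add atoms: none
Why: Fluoride-mediated desilylation under buffered acidic conditions removes both silyl ethers without acyl migration or isomerization of the trisubstituted alkene.

**Compound list**
1 | 6-methoxynaphthalen-2-ol | COc1ccc2cc(O)ccc2c1 | starting material
2 | 6-methoxy-1,1-dimethylnaphthalen-2(1H)-one | O=C1C=Cc2cc(OC)ccc2C1(C)C | intermediate
3 | (R)-6-methoxy-1,1-dimethyl-1,2-dihydronaphthalen-2-ol | O[C@@H]1C=Cc2cc(OC)ccc2C1(C)C | intermediate
4 | (R)-6-methoxy-1,1-dimethyl-1,2,3,4,5,8-hexahydronaphthalen-2-ol | O[C@@H]1CCC2=C(CC=C(OC)C2)C1(C)C | intermediate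
5 | (R)-6-hydroxy-5,5-dimethyl-3,4,5,6,7,8-hexahydronaphthalen-2(1H)-one | O[C@@H]1CCC2=C(CCC(=O)C2)C1(C)C | intermediate
6 | (4aS,6R)-6-hydroxy-5,5-dimethyl-4,4a,5,6,7,8-hexahydronaphthalen-2(3H)-one | O[C@@H]1CCC2=CC(=O)CC[C@@H]2C1(C)C | intermediate
7 | 4,4,10β-trimethyl-3α,8-bis(trimethylsilyloxy)-5βH-decal-8-ene | C[Si](C)(C)O[C@@H]1CC[C@@]2(C)[C@H](CCC(O[Si](C)(C)C)=C2)C1(C)C | intermediate
8 | (S)-5-methoxy-3-methyl-5-oxopentanoic acid | OC(=O)C[C@H](C)CC(=O)OC | starting material
9 | methyl (S)-5-hydroxy-3-methylpentanoate | OCC[C@H](C)CC(=O)OC | intermediate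
10 | methyl (R)-5-iodo-3-methylpentanoate | ICC[C@H](C)CC(=O)OC | intermediate
11 | lithium 4,4,10β-trimethyl-3α-(trimethylsilyloxy)-5βH-decal-8-en-8-olate | C[Si](C)(C)O[C@@H]1CC[C@@]2(C)[C@H](CCC([O-])=C2)C1(C)C.[Li+] | intermediate
12 | methyl (13S)-8-oxo-3α-(trimethylsilyloxy)-17-nor-5β-labdan-15-oate | C[Si](C)(C)O[C@@H]1CC[C@@]2(C)[C@H](CCC(=O)[C@@H]2CC[C@H](C)CC(=O)OC)C1(C)C | intermediate
13 | methyl (13S)-3α-hydroxy-8-oxo-17-nor-5β-labdan-15-oate | O[C@@H]1CC[C@@]2(C)[C@H](CCC(=O)[C@@H]2CC[C@H](C)CC(=O)OC)C1(C)C | intermediate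
14 | methyl (13S)-3α-hydroxy-8-(trifluoromethanesulfonyloxy)-17-nor-5β-labd-7-en-15-oate | O[C@@H]1CC[C@@]2(C)[C@H](CC=C(OS(=O)(=O)C(F)(F)F)[C@@H]2CC[C@H](C)CC(=O)OC)C1(C)C | intermediate
15 | methyl (13S)-3-oxo-8-(trifluoromethanesulfonyloxy)-17-nor-5β-labd-7-en-15-oate | O=C1CC[C@@]2(C)[C@H](CC=C(OS(=O)(=O)C(F)(F)F)[C@@H]2CC[C@H](C)CC(=O)OC)C1(C)C | intermediate
16 | methyl (13S)-3-(tert-butyldimethylsilyloxy)-8-(trifluoromethanesulfonyloxy)-17-nor-5β-labda-2,7-dien-15-oate | CC(C)(C)[Si](C)(C)OC1=CC[C@@]2(C)[C@H](CC=C(OS(=O)(=O)C(F)(F)F)[C@@H]2CC[C@H](C)CC(=O)OC)C1(C)C | intermediate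
17 | methyl (13S)-2α-(tert-butyldimethylsilyloxy)-3-oxo-8-(trifluoromethanesulfonyloxy)-17-nor-5β-labd-7-en-15-oate | O=C1[C@H](O[Si](C)(C)C(C)(C)C)C[C@@]2(C)[C@H](CC=C(OS(=O)(=O)C(F)(F)F)[C@@H]2CC[C@H](C)CC(=O)OC)C1(C)C | intermediate
18 | (S)-2-hydroxy-2-methylbutanoic acid | CC[C@](C)(O)C(=O)O | starting material
19 | triethylsilyl (S)-2-methyl-2-(triethylsilyloxy)butanoate | CC[C@](C)(O[Si](CC)(CC)CC)C(=O)O[Si](CC)(CC)CC | intermediate
20 | (S)-2-methyl-2-(triethylsilyloxy)butanoyl chloride | CC[C@](C)(O[Si](CC)(CC)CC)C(Cl)=O | intermediate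
21 | lithium 3α-alkoxide of methyl (13S)-2α-(tert-butyldimethylsilyloxy)-3α-hydroxy-8-(trifluoromethanesulfonyloxy)-17-nor-5β-labd-7-en-15-oate | [Li+].[O-][C@@H]1[C@H](O[Si](C)(C)C(C)(C)C)C[C@@]2(C)[C@H](CC=C(OS(=O)(=O)C(F)(F)F)[C@@H]2CC[C@H](C)CC(=O)OC)C1(C)C | intermediate
22 | methyl (13S)-2α-(tert-butyldimethylsilyloxy)-3α-[(S)-2-methyl-2-(triethylsilyloxy)butanoyloxy]-8-(trifluoromethanesulfonyloxy)-17-nor-5β-labd-7-en-15-oate | CC[C@](C)(O[Si](CC)(CC)CC)C(=O)O[C@@H]1[C@H](O[Si](C)(C)C(C)(C)C)C[C@@]2(C)[C@H](CC=C(OS(=O)(=O)C(F)(F)F)[C@@H]2CC[C@H](C)CC(=O)OC)C1(C)C | intermediate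
23 | methyl (13S)-2α-(tert-butyldimethylsilyloxy)-3α-[(S)-2-methyl-2-(triethylsilyloxy)butanoyloxy]-5β-labd-7-en-15-oate | CC[C@](C)(O[Si](CC)(CC)CC)C(=O)O[C@@H]1[C@H](O[Si](C)(C)C(C)(C)C)C[C@@]2(C)[C@H](CC=C(C)[C@@H]2CC[C@H](C)CC(=O)OC)C1(C)C | intermediate
24 | (13S)-2α-(tert-butyldimethylsilyloxy)-3α-[(S)-2-methyl-2-(triethylsilyloxy)butanoyloxy]-5β-labd-7-en-15-oic acid | CC[C@](C)(O[Si](CC)(CC)CC)C(=O)O[C@@H]1[C@H](O[Si](C)(C)C(C)(C)C)C[C@@]2(C)[C@H](CC=C(C)[C@@H]2CC[C@H](C)CC(=O)O)C1(C)C | intermediate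
25 | (13S)-2α-hydroxy-3α-[(S)-2-hydroxy-2-methylbutanoyloxy]-5β-labd-7-en-15-oic acid | CC[C@](C)(O)C(=O)O[C@@H]1[C@H](O)C[C@@]2(C)[C@H](CC=C(C)[C@@H]2CC[C@H](C)CC(=O)O)C1(C)C | target

**Step count**
Total: 15 steps. Longest linear sequence: 12 steps (1, 2, 3, 4, 7, 8, 9, 10, 12, 13, 14, 15).

**Three steps most likely to fail**

Step 2. The enone carbonyl lies between a vinyl group and a quaternary carbon, so the sense and level of induction in the CBS reduction are not certain. The fallback sets out from 2. Hydrogenation (H2, Pd/C, EtOAc) gives 6-methoxy-1,1-dimethyl-3,4-dihydronaphthalen-2(1H)-one F1, whose carbonyl is flanked by CH2 and a quaternary carbon. CBS reduction ((S)-2-methyl-CBS-oxazaborolidine, BH3·SMe2, THF) then gives (R)-6-methoxy-1,1-dimethyl-1,2,3,4-tetrahydronaphthalen-2-ol F2 with the usual tert-alkyl ketone selectivity. F2 under the conditions of step 3 gives the dienol ether 4, and the route continues from there to 6.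

Step 7. Alkylation of a hindered enolate next to a quaternary carbon with an unactivated primary iodide may be slow and may suffer proton transfer. The fallback sets out from 7 (with an aldehyde made from 9) and replaces alkylation by aldol addition and deoxygenation. Alcohol 9 is oxidized (Dess–Martin periodinane) to methyl (S)-3-methyl-5-oxopentanoate F3. Enolate 11 (from 7 and MeLi) adds to F3 at −78 °C from the same β face to give methyl (13S)-11-hydroxy-8-oxo-3α-(trimethylsilyloxy)-17-nor-5β-labdan-15-oate F4 (either C11 epimer). 1,1'-Thiocarbonyldiimidazole and DMAP convert the new hydroxyl into the imidazolylthiocarbonate F5. Barton–McCombie deoxygenation (Bu3SnH, AIBN, toluene, 90 °C) then returns to the route at 12, and the acid wash gives 13.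

Step 10. The α-face selectivity of the peracid rests on a conformational argument for a flexible cis-decalin; if the electrophile prefers the β face, the 2β-epimer forms. The fallback sets out from 14 and uses a reaction that places the cis-diol on the face opposite to the one the electrophile prefers, forming the C3 ester by C–O bond formation. Burgess dehydration of 14 (benzene, 50 °C) gives methyl (13S)-8-(trifluoromethanesulfonyloxy)-17-nor-5β-labda-2,7-dien-15-oate F6. Acid 18 and Ag2O give silver (S)-2-hydroxy-2-methylbutanoate F7. Woodward–Prévost cis-hydroxylation of F6 (I2, F7, wet benzene) proceeds through the iodo ester and the acyloxonium ion to the 2α-hydroxy 3α-ester, methyl (13S)-2α-hydroxy-3α-[(S)-2-hydroxy-2-methylbutanoyloxy]-8-(trifluoromethanesulfonyloxy)-17-nor-5β-labd-7-en-15-oate F8. Negishi methylation (MeZnCl, Pd(PPh3)4) gives methyl (13S)-2α-hydroxy-3α-[(S)-2-hydroxy-2-methylbutanoyloxy]-5β-labd-7-en-15-oate F9. Me3SnOH (1,2-dichloroethane, 80 °C) cleaves the methyl ester without acyl migration and comes back to the route at 25.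

**Further compounds**
F1 | step 2 | 6-methoxy-1,1-dimethyl-3,4-dihydronaphthalen-2(1H)-one | O=C1CCc2cc(OC)ccc2C1(C)C
F2 | step 2 | (R)-6-methoxy-1,1-dimethyl-1,2,3,4-tetrahydronaphthalen-2-ol | O[C@@H]1CCc2cc(OC)ccc2C1(C)C
F3 | step 7 | methyl (S)-3-methyl-5-oxopentanoate | O=CC[C@H](C)CC(=O)OC
F4 | step 7 | methyl (13S)-11-hydroxy-8-oxo-3α-(trimethylsilyloxy)-17-nor-5β-labdan-15-oate | C[Si](C)(C)O[C@@H]1CC[C@@]2(C)[C@H](CCC(=O)[C@@H]2C(O)C[C@H](C)CC(=O)OC)C1(C)C
F5 | step 7 | methyl (13S)-11-(imidazol-1-ylthiocarbonyloxy)-8-oxo-3α-(trimethylsilyloxy)-17-nor-5β-labdan-15-oate | C[Si](C)(C)O[C@@H]1CC[C@@]2(C)[C@H](CCC(=O)[C@@H]2C(OC(=S)n3ccnc3)C[C@H](C)CC(=O)OC)C1(C)C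
F6 | step 10 | methyl (13S)-8-(trifluoromethanesulfonyloxy)-17-nor-5β-labda-2,7-dien-15-oate | C1=CC[C@@]2(C)[C@H](CC=C(OS(=O)(=O)C(F)(F)F)[C@@H]2CC[C@H](C)CC(=O)OC)C1(C)C
F7 | step 10 | silver (S)-2-hydroxy-2-methylbutanoate | CC[C@](C)(O)C(=O)[O-].[Ag+]
F8 | step 10 | methyl (13S)-2α-hydroxy-3α-[(S)-2-hydroxy-2-methylbutanoyloxy]-8-(trifluoromethanesulfonyloxy)-17-nor-5β-labd-7-en-15-oate | CC[C@](C)(O)C(=O)O[C@@H]1[C@H](O)C[C@@]2(C)[C@H](CC=C(OS(=O)(=O)C(F)(F)F)[C@@H]2CC[C@H](C)CC(=O)OC)C1(C)C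
F9 | step 10 | methyl (13S)-2α-hydroxy-3α-[(S)-2-hydroxy-2-methylbutanoyloxy]-5β-labd-7-en-15-oate | CC[C@](C)(O)C(=O)O[C@@H]1[C@H](O)C[C@@]2(C)[C@H](CC=C(C)[C@@H]2CC[C@H](C)CC(=O)OC)C1(C)C
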